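## Retrosynthetic overview
1. The acid comes from its methyl ester. The side chain is cut at the C2'–C3' sp3–sp3 bond, a Pd-catalysed alkyl–alkyl Suzuki coupling of a small dioxolane bromide with the 9-BBN adduct of a C14 tetraene.
2. The tetraene comes from a Pd-catalysed alkenyl–alkenyl Suzuki coupling. The partners are (E)-1-iodoocta-1,7-diene (6-bromohexene, acetylide, hydrozirconation) and an (E,E)-hexadienyl boronate (pentenal, Corey–Fuchs, hydroboration).
3. The only ring, the 1,2-dioxolane, is closed in the core branch by a new Pd(II)-catalysed peroxypalladation/methoxycarbonylation of a homoallylic tertiary hydroperoxide. This one step makes O–C3, the C–CO2Me bond and the C3 stereocentre.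
4. The hydroperoxide (C5 stereocentre) comes from invertive perhydrolysis of an (R)-2,2-disubstituted oxetane. The oxetane comes from (S)-2-methylglycidol (Sharpless epoxidation of methallyl alcohol), isopropenyl Grignard and a sulfoxonium ylide.

Assumption: the SMILES is read as (3R,5R), with the two ring methyl groups cis. The sense of induction of the BOXAX ligand in step 6 cannot be predicted. The cis/trans outcome of a test run settles the choice of enantiomer.

## Route

**Core branch**

Step 1
Reactants: 1 2-methylprop-2-en-1-ol (methallyl alcohol)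
Product: 2 (S)-(2-methyloxiran-2-yl)methanol ((S)-2-methylglycidol)
Conditions: Ti(OiPr)4 (5 mol %), L-(+)-DIPT (6 mol %), cumene hydroperoxide, 4 Å MS, CH2Cl2, −20 °C
Reagents that add atoms: cumene hydroperoxide, CC(C)(OO)c1ccccc1
Why: Katsuki–Sharpless asymmetric epoxidation, in which the Ti/L-(+)-tartrate complex binds the allylic alcohol and delivers oxygen to one alkene face, setting the quaternary carbon (the later C5) as S in about 92–95% ee.

Step 2
Reactants: 2 (S)-2-methylglycidol; 3 isopropenylmagnesium bromide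
Product: 4 (2R)-2,4-dimethylpent-4-ene-1,2-diol
Conditions: 3 (3 equiv), CuI (10 mol %), THF, −30 → 0 °C; aqueous work-up
Reagents that add atoms: none
Why: Copper-catalysed Grignard opening of an epoxide (SN2) occurs at the unhindered CH2, so the quaternary centre is untouched (S becomes R only through CIP ranking), and the Payne rearrangement of the alkoxide is degenerate and cannot racemise it.

Step 3
Reactants: 4 (2R)-2,4-dimethylpent-4-ene-1,2-diol
Product: 5 (2R)-2-hydroxy-2,4-dimethylpent-4-en-1-yl 4-methylbenzenesulfonate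
Conditions: TsCl (1.05 equiv), Et3N, Bu2SnO (2 mol %), CH2Cl2, 0 °C → rt
Reagents that add atoms: 4-toluenesulfonyl chloride, Cc1ccc(cc1)S(=O)(=O)Cl
Why: Selective sulfonylation (stannylene-catalysed tosylation) reaches only the primary hydroxyl because the tertiary one is too hindered.

Step 4
Reactants: 5 (2R)-2-hydroxy-2,4-dimethylpent-4-en-1-yl 4-methylbenzenesulfonate
Product: 7 (2R)-2-methyl-2-(2-methylprop-2-en-1-yl)oxetane, via (2R)-2-methyl-2-(2-methylprop-2-en-1-yl)oxirane 6 (not isolated)
Conditions: Me3S(O)I (3.5 equiv), KOtBu (4.5 equiv), t-BuOH, 50 °C, 48 h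
Reagents that add atoms: trimethylsulfoxonium iodide, C[S+](C)(C)=O.[I-]
Why: Base closes the tosyloxy alcohol to the epoxide (Williamson type), then dimethylsulfoxonium methylide opens it at CH2 and the alkoxide expels DMSO in a 4-exo-tet closure (Corey–Chaykovsky-type epoxide-to-oxetane ring expansion), with the C–O bond at the stereocentre never broken.

Step 5
Reactants: 7 (2R)-2-methyl-2-(2-methylprop-2-en-1-yl)oxetane
Product: 8 (3S)-3-hydroperoxy-3,5-dimethylhex-5-en-1-ol
Conditions: anhydrous H2O2 (about 3 M in Et2O, 10 equiv), TMSOTf (10 mol %), Et2O, −25 → 0 °C (blast shield)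
Reagents that add atoms: hydrogen peroxide, OO
Why: Lewis acid catalysed perhydrolysis of a 2,2-disubstituted oxetane is a strain-driven, borderline SN2 opening at the tertiary carbon in which H2O2 enters anti to the leaving oxygen, so the C5–O bond is set with inversion.

Step 6
Reactants: 8 (3S)-3-hydroperoxy-3,5-dimethylhex-5-en-1-ol
Product: 9 methyl 2-[(3R,5R)-5-(2-hydroxyethyl)-3,5-dimethyl-1,2-dioxolan-3-yl]acetate
Conditions: Pd(OCOCF3)2 (10 mol %), Bn-BOXAX (20 mol %, axis and centres of like configuration, enantiomer chosen for the (3R,5R) product), p-benzoquinone (2 equiv), CO (1 atm), MeOH, 0 °C → rt, dark; chromatographic removal of the trans isomer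
Reagents that add atoms: carbon monoxide, [C-]#[O+]; methanol, CO
Why: Proposed new method: a ligand-controlled 5-exo peroxypalladation/methoxycarbonylation, in which cationic Pd(II)–BOXAX binds the 1,1-disubstituted alkene, the terminal oxygen of the hydroperoxide (more acidic and nucleophilic than the primary OH, and closing the smaller ring) adds to the internal carbon, the neopentyl-type σ-alkyl-Pd has no β-hydrogen and therefore inserts CO and is cleaved by MeOH, and benzoquinone returns Pd(0) to Pd(II); the ligand selects the alkene face and sets C3 as R (methyls cis), and because the minor enantiomer of 8 is channelled into the separable trans isomer the ee of 9 rises; the closest known reaction types are the Semmelhack-type intramolecular oxypalladation–alkoxycarbonylation of alkenols (enantioselective domino Wacker–carbonylation with BOXAX ligands) and the Pd(II)-catalysed Wacker-type cyclisation of unsaturated hydroperoxides to cyclic peroxides, which ends by β-hydride elimination and has not been intercepted with CO or run under ligand control.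

Step 7
Reactants: 9 methyl 2-[(3R,5R)-5-(2-hydroxyethyl)-3,5-dimethyl-1,2-dioxolan-3-yl]acetate
Product: 11 methyl 2-[(3R,5S)-5-(2-bromoethyl)-3,5-dimethyl-1,2-dioxolan-3-yl]acetate, via methyl 2-[(3R,5R)-3,5-dimethyl-5-[2-(methylsulfonyloxy)ethyl]-1,2-dioxolan-3-yl]acetate 10 (not isolated)
Conditions: MsCl, Et3N, CH2Cl2, 0 °C; then LiBr (5 equiv), acetone, rt → 40 °C
Reagents that add atoms: methanesulfonyl chloride, CS(=O)(=O)Cl (atoms in 10 only); lithium bromide, [Li+].[Br-]
Why: Mesylation followed by Finkelstein-type SN2 displacement works at an unhindered primary carbon without phosphines or reductants that would attack the O–O bond (R to S at C5 is only a CIP change).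

**Chain branch**

Step 8
Reactants: 12 6-bromohex-1-ene; 13 lithium acetylide–ethylenediamine complex
Product: 14 oct-1-en-7-yne
Conditions: DMSO, 0 °C → rt
Reagents that add atoms: none
Why: SN2 alkylation of lithium acetylide with a primary bromide in DMSO is clean and leaves the terminal alkene alone.

Step 9
Reactants: 14 oct-1-en-7-yne
Product: 16 (1E)-1-iodoocta-1,7-diene, via chlorobis(cyclopentadienyl)[(1E)-octa-1,7-dien-1-yl]zirconium 15 (not isolated)
Conditions: Cp2Zr(H)Cl (1.0 equiv), CH2Cl2, 0 °C → rt, dark; then I2 (1.0 equiv), 0 °C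
Reagents that add atoms: Schwartz reagent, Cl[ZrH](C1C=CC=C1)C1C=CC=C1 (atoms in 15 only); iodine, II
Why: Hydrozirconation with one equivalent of Schwartz reagent is faster at the terminal alkyne than at the terminal alkene and is syn and terminal-selective, and iodinolysis of the C–Zr bond goes with retention, which sets the E-iodide.

Step 10
Reactants: 17 (2E)-pent-2-enal
Product: 18 (3E)-1,1-dibromohexa-1,3-diene
Conditions: CBr4 (2 equiv), PPh3 (4 equiv), CH2Cl2, 0 °C
Reagents that add atoms: carbon tetrabromide, BrC(Br)(Br)Br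
Why: The first stage of the Corey–Fuchs reaction (Ramirez dibromo-olefination by Ph3P=CBr2) works well on enals and does not touch the E-alkene.

Step 11
Reactants: 18 (3E)-1,1-dibromohexa-1,3-diene
Product: 20 (3E)-hex-3-en-1-yne, via lithium (3E)-hex-3-en-1-yn-1-ide 19 (not isolated)
Conditions: n-BuLi (2.1 equiv), Et2O, −78 → 0 °C; then H2O; product kept as a distilled ether solution
Reagents that add atoms: n-butyllithium, [Li]CCCC (Li in 19 only)
Why: In the second stage of the Corey–Fuchs reaction, Br/Li exchange, Fritsch–Buttenberg–Wiechell-type loss of LiBr and deprotonation give the acetylide, which water protonates.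

Step 12
Reactants: 20 (3E)-hex-3-en-1-yne
Product: 21 2-[(1E,3E)-hexa-1,3-dien-1-yl]-4,4,5,5-tetramethyl-1,3,2-dioxaborolane
Conditions: HBpin (1.1 equiv), Cp2Zr(H)Cl (10 mol %), Et3N (10 mol %), sealed tube, 50 °C
Reagents that add atoms: pinacolborane, [H]B1OC(C)(C)C(C)(C)O1
Why: Zirconocene-catalysed hydroboration adds H–B syn to the alkyne only, with boron at the terminal carbon, giving the E,E-dienyl boronate.

Step 13
Reactants: 16 (1E)-1-iodoocta-1,7-diene; 21 2-[(1E,3E)-hexa-1,3-dien-1-yl]-4,4,5,5-tetramethyl-1,3,2-dioxaborolane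
Product: 22 (7E,9E,11E)-tetradeca-1,7,9,11-tetraene
Conditions: Pd(PPh3)4 (5 mol %), K3PO4 (3 equiv), THF/H2O, rt → 40 °C, degassed, dark
Reagents that add atoms: none
Why: Suzuki–Miyaura alkenyl–alkenyl coupling goes with retention at both partners, which gives the all-E triene, and the isolated vinyl group is not involved at this temperature.

**Union and end game**

Step 14
Reactants: 22 (7E,9E,11E)-tetradeca-1,7,9,11-tetraene; 11 methyl 2-[(3R,5S)-5-(2-bromoethyl)-3,5-dimethyl-1,2-dioxolan-3-yl]acetate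
Product: 24 methyl 2-[(3R,5R)-5-[(9E,11E,13E)-hexadeca-9,11,13-trien-1-yl]-3,5-dimethyl-1,2-dioxolan-3-yl]acetate, via 9-[(7E,9E,11E)-tetradeca-7,9,11-trien-1-yl]-9-borabicyclo[3.3.1]nonane 23 (not isolated)
Conditions: 22 (1.3 equiv), 9-BBN-H (1.25 equiv), THF, 0 °C → rt; then 11, Pd(OAc)2 (5 mol %), PCy3 (10 mol %), K3PO4·H2O (1.5 equiv), THF, rt, dark
Reagents that add atoms: 9-borabicyclo[3.3.1]nonane, [H]B1C2CCCC1CCC2 (atoms in 23 only)
Why: 9-BBN hydroborates the monosubstituted terminal alkene far faster than the conjugated internal triene, and the alkyl–alkyl Suzuki–Miyaura coupling with the bulky, electron-rich Pd/PCy3 catalyst joins the primary bromide to the B-alkyl group at room temperature faster than β-hydride elimination, under mild conditions that the hindered dialkyl peroxide, the ester and the triene should tolerate, with no stereocentre touched.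

Step 15
Reactants: 24 methyl 2-[(3R,5R)-5-[(9E,11E,13E)-hexadeca-9,11,13-trien-1-yl]-3,5-dimethyl-1,2-dioxolan-3-yl]acetate
Product: 26 2-[(3R,5R)-5-[(9E,11E,13E)-hexadeca-9,11,13-trien-1-yl]-3,5-dimethyl-1,2-dioxolan-3-yl]acetic acid, via lithium 2-[(3R,5R)-5-[(9E,11E,13E)-hexadeca-9,11,13-trien-1-yl]-3,5-dimethyl-1,2-dioxolan-3-yl]acetate 25 (not isolated)
Conditions: LiOH (3 equiv), THF/H2O 3:1, 0 °C → rt; then 0.5 M HCl to pH 4, 0 °C
Reagents that add atoms: lithium hydroxide, [Li+].[OH-]
Why: Saponification of the unhindered methyl ester at low temperature is faster than β-elimination of the peroxide, and both peroxide carbons are fully substituted (no Kornblum–DeLaMare cleavage), so neither stereocentre is affected.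

## Compound list
1 | 2-methylprop-2-en-1-ol | C=C(C)CO | starting material
2 | (S)-(2-methyloxiran-2-yl)methanol | OC[C@@]1(C)CO1 | intermediate
3 | isopropenylmagnesium bromide | CC(=C)[Mg]Br | starting material
4 | (2R)-2,4-dimethylpent-4-ene-1,2-diol | OC[C@@](O)(C)CC(C)=C | intermediate
5 | (2R)-2-hydroxy-2,4-dimethylpent-4-en-1-yl 4-methylbenzenesulfonate | Cc1ccc(cc1)S(=O)(=O)OC[C@@](O)(C)CC(C)=C | intermediate
6 | (2R)-2-methyl-2-(2-methylprop-2-en-1-yl)oxirane | O1C[C@@]1(C)CC(C)=C | intermediate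
7 | (2R)-2-methyl-2-(2-methylprop-2-en-1-yl)oxetane | O1CC[C@@]1(C)CC(C)=C | intermediate
8 | (3S)-3-hydroperoxy-3,5-dimethylhex-5-en-1-ol | OCC[C@](OO)(C)CC(C)=C | intermediate
9 | methyl 2-[(3R,5R)-5-(2-hydroxyethyl)-3,5-dimethyl-1,2-dioxolan-3-yl]acetate | OCC[C@]1(C)C[C@](C)(CC(=O)OC)OO1 | intermediate
10 | methyl 2-[(3R,5R)-3,5-dimethyl-5-[2-(methylsulfonyloxy)ethyl]-1,2-dioxolan-3-yl]acetate | CS(=O)(=O)OCC[C@]1(C)C[C@](C)(CC(=O)OC)OO1 | intermediate
11 | methyl 2-[(3R,5S)-5-(2-bromoethyl)-3,5-dimethyl-1,2-dioxolan-3-yl]acetate | BrCC[C@]1(C)C[C@](C)(CC(=O)OC)OO1 | intermediate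
12 | 6-bromohex-1-ene | C=CCCCCBr | starting material
13 | lithium acetylide–ethylenediamine complex | [Li]C#C.NCCN | starting material
14 | oct-1-en-7-yne | C=CCCCCC#C | intermediate
15 | chlorobis(cyclopentadienyl)[(1E)-octa-1,7-dien-1-yl]zirconium | C=CCCCC/C=C/[Zr](Cl)(C1C=CC=C1)C1C=CC=C1 | intermediate
16 | (1E)-1-iodoocta-1,7-diene | C=CCCCC/C=C/I | intermediate
17 | (2E)-pent-2-enal | CC/C=C/C=O | starting material
18 | (3E)-1,1-dibromohexa-1,3-diene | CC/C=C/C=C(Br)Br | intermediate
19 | lithium (3E)-hex-3-en-1-yn-1-ide | CC/C=C/C#C[Li] | intermediate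
20 | (3E)-hex-3-en-1-yne | CC/C=C/C#C | intermediate
21 | 2-[(1E,3E)-hexa-1,3-dien-1-yl]-4,4,5,5-tetramethyl-1,3,2-dioxaborolane | CC/C=C/C=C/B1OC(C)(C)C(C)(C)O1 | intermediate
22 | (7E,9E,11E)-tetradeca-1,7,9,11-tetraene | C=CCCCC/C=C/C=C/C=C/CC | intermediate
23 | 9-[(7E,9E,11E)-tetradeca-7,9,11-trien-1-yl]-9-borabicyclo[3.3.1]nonane | CC/C=C/C=C/C=C/CCCCCCB1C2CCCC1CCC2 | intermediate
24 | methyl 2-[(3R,5R)-5-[(9E,11E,13E)-hexadeca-9,11,13-trien-1-yl]-3,5-dimethyl-1,2-dioxolan-3-yl]acetate | CC/C=C/C=C/C=C/CCCCCCCC[C@]1(C)C[C@](C)(CC(=O)OC)OO1 | intermediate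
25 | lithium 2-[(3R,5R)-5-[(9E,11E,13E)-hexadeca-9,11,13-trien-1-yl]-3,5-dimethyl-1,2-dioxolan-3-yl]acetate | CC/C=C/C=C/C=C/CCCCCCCC[C@]1(C)C[C@](C)(CC(=O)[O-])OO1.[Li+] | intermediate
26 | 2-[(3R,5R)-5-[(9E,11E,13E)-hexadeca-9,11,13-trien-1-yl]-3,5-dimethyl-1,2-dioxolan-3-yl]acetic acid | CC/C=C/C=C/C=C/CCCCCCCC[C@]1(C)C[C@](C)(CC(=O)O)OO1 | target

## Step count and risks
Total step count: 15. Longest linear sequence: 9 (steps 1–7, 14, 15).

**1. Step 6 (the new peroxypalladation/carbonylation).**
- Risks: Pd-mediated decomposition of the hydroperoxide, oxidation of CO by the hydroperoxide, competing attack by the primary OH, and poor face selectivity.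
- The fallback uses known chemistry, sets out from 7 and comes back at 9.
- Cross metathesis of 7 with methyl acrylate (Hoveyda–Grubbs II, CH2Cl2, 40 °C) gives methyl (2E)-3-methyl-4-[(2R)-2-methyloxetan-2-yl]but-2-enoate F1.
- Perhydrolysis as in step 5 gives methyl (2E,5S)-5-hydroperoxy-7-hydroxy-3,5-dimethylhept-2-enoate F2.
- Catalytic Et2NH in CF3CH2OH then triggers the established 5-exo conjugate addition of a hydroperoxide to an enoate. This gives 9 and its C3 epimer (about 1:1 to 3:1 expected), separated by chromatography.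

**2. Step 14 (alkyl–alkyl Suzuki coupling next to a peroxide).**
- Risks: O–O insertion or reduction by Pd(0)/PCy3 or by residual borane, β-hydride elimination, and triene isomerisation.
- The fallback sets out from 9 and comes back at 24. It replaces the coupling by two olefinations.
- Dess–Martin oxidation of 9 gives methyl 2-[(3R,5S)-3,5-dimethyl-5-(2-oxoethyl)-1,2-dioxolan-3-yl]acetate F3.
- Salt-free Wittig reaction with the ylide of [7-(tert-butyldimethylsilyloxy)heptyl]triphenylphosphonium bromide (NaHMDS, THF, −78 °C) gives methyl 2-[(3R,5R)-5-[(2Z)-9-(tert-butyldimethylsilyloxy)non-2-en-1-yl]-3,5-dimethyl-1,2-dioxolan-3-yl]acetate F4.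
- Diimide (2-nitrobenzenesulfonyl hydrazide, Et3N), which spares peroxides, gives methyl 2-[(3R,5R)-5-[9-(tert-butyldimethylsilyloxy)nonyl]-3,5-dimethyl-1,2-dioxolan-3-yl]acetate F5.
- HF·pyridine gives methyl 2-[(3R,5R)-5-(9-hydroxynonyl)-3,5-dimethyl-1,2-dioxolan-3-yl]acetate F6.
- Dess–Martin oxidation gives methyl 2-[(3R,5R)-3,5-dimethyl-5-(9-oxononyl)-1,2-dioxolan-3-yl]acetate F7.
- Horner–Wadsworth–Emmons reaction with pre-lithiated diethyl [(2E,4E)-hepta-2,4-dien-1-yl]phosphonate (THF, −78 °C) gives 24.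

**3. Step 5 (intermolecular perhydrolysis).**
- Risks: a moderate yield, partial loss of stereochemical fidelity, and acid-triggered Markovnikov closure of 8 onto its own alkene.
- The fallback sets out from 7 and comes back at 11. It delivers the peroxide intramolecularly.
- Ozonolysis of 7 in CH2Cl2/MeOH at −78 °C gives (2S)-2-(2-hydroperoxy-2-methoxypropyl)-2-methyloxetane F8.
- Catalytic TMSOTf makes its hydroperoxide open the oxetane in a 5-exo, invertive closure. The product is 2-[(3R,5RS)-5-methoxy-3,5-dimethyl-1,2-dioxolan-3-yl]ethan-1-ol F9.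
- MsCl/Et3N gives 2-[(3R,5RS)-5-methoxy-3,5-dimethyl-1,2-dioxolan-3-yl]ethyl methanesulfonate F10.
- LiBr gives (3S,5RS)-3-(2-bromoethyl)-5-methoxy-3,5-dimethyl-1,2-dioxolane F11.
- The known Lewis acid mediated substitution of an alkoxydioxolane via its peroxycarbenium ion (TiCl4, 1-methoxy-1-(trimethylsilyloxy)ethene, CH2Cl2, −78 °C) gives 11 and its C3 epimer, which are separated by chromatography.

## Further compounds
F1 | step 6 | methyl (2E)-3-methyl-4-[(2R)-2-methyloxetan-2-yl]but-2-enoate | O1CC[C@@]1(C)C/C(C)=C/C(=O)OC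
F2 | step 6 | methyl (2E,5S)-5-hydroperoxy-7-hydroxy-3,5-dimethylhept-2-enoate | OCC[C@](OO)(C)C/C(C)=C/C(=O)OC
F3 | step 14 | methyl 2-[(3R,5S)-3,5-dimethyl-5-(2-oxoethyl)-1,2-dioxolan-3-yl]acetate | O=CC[C@]1(C)C[C@](C)(CC(=O)OC)OO1
F4 | step 14 | methyl 2-[(3R,5R)-5-[(2Z)-9-(tert-butyldimethylsilyloxy)non-2-en-1-yl]-3,5-dimethyl-1,2-dioxolan-3-yl]acetate | CC(C)(C)[Si](C)(C)OCCCCCC/C=C\C[C@]1(C)C[C@](C)(CC(=O)OC)OO1
F5 | step 14 | methyl 2-[(3R,5R)-5-[9-(tert-butyldimethylsilyloxy)nonyl]-3,5-dimethyl-1,2-dioxolan-3-yl]acetate | CC(C)(C)[Si](C)(C)OCCCCCCCCC[C@]1(C)C[C@](C)(CC(=O)OC)OO1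
F6 | step 14 | methyl 2-[(3R,5R)-5-(9-hydroxynonyl)-3,5-dimethyl-1,2-dioxolan-3-yl]acetate | OCCCCCCCCC[C@]1(C)C[C@](C)(CC(=O)OC)OO1
F7 | step 14 | methyl 2-[(3R,5R)-3,5-dimethyl-5-(9-oxononyl)-1,2-dioxolan-3-yl]acetate | O=CCCCCCCCC[C@]1(C)C[C@](C)(CC(=O)OC)OO1
F8 | step 5 | (2S)-2-(2-hydroperoxy-2-methoxypropyl)-2-methyloxetane | O1CC[C@@]1(C)CC(C)(OC)OO
F9 | step 5 | 2-[(3R,5RS)-5-methoxy-3,5-dimethyl-1,2-dioxolan-3-yl]ethan-1-ol | OCC[C@]1(C)CC(C)(OC)OO1
F10 | step 5 | 2-[(3R,5RS)-5-methoxy-3,5-dimethyl-1,2-dioxolan-3-yl]ethyl methanesulfonate | CS(=O)(=O)OCC[C@]1(C)CC(C)(OC)OO1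
F11 | step 5 | (3S,5RS)-3-(2-bromoethyl)-5-methoxy-3,5-dimethyl-1,2-dioxolane | BrCC[C@]1(C)CC(C)(OC)OO1
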